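**Retrosynthetic overview**
1. The C11–O aryl ether (isofraxidin) and the C2 acetate are attached last, both by Mitsunobu reactions; the acetate goes on with inversion at C2.
2. Ring A (C1–C5, C10) comes from a five-membered ring (C3, C2, C1, C10, C5) by inserting C4(CH3)2 between C3 and C5. The enabling feature is the C3 ketone flanked by the quaternary C4, which is bonded to the ring-fusion carbon C5 (semipinacol retron: carbinol C3, cation C4, migrating C5).
3. In the contracted ring the C3 carbonyl sits next to C5, so C5=C10 is an enone with C10 as β-carbon. One intramolecular Hosomi–Sakurai closure of a (Z)-allylsilane then gives ring B (C5–C10), the quaternary C10, C9 and the exocyclic C8=C12.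
4. The cyclisation substrate is a B-alkyl Suzuki–Miyaura union of an allylsilane diene (from propargyl alcohol) with an (S)-5-silyloxy-2-bromo-3-methylcyclopentenone. Its single stereocentre (lipase resolution) relays C10, C9 and C5 and is itself inverted at the end.
5. Ring order: cyclopentenone (bought) → ring B (step 9) → ring A by enlargement of the five-membered ring (step 12); the coumarin is bought.

Key step: step 12

Remark on the structure: the SMILES defines a cis-fused decalin, (2R,5S,9S,10S). H5, the C10 methyl and the C9–CH2O arm lie on one face (β); the C2 acetate lies on the other (α). Locants are terpenoid (drimane) locants: C11 = CH2O on C9, C12 = exocyclic CH2 on C8; "5β" means H5 syn to the C10 methyl.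
Assumption: the lipase in step 6 acylates the (R)-alcohol faster, as is usual for secondary alcohols; if the sense is opposite, the acetate formed is the (S)-material and is carried on after enzymatic hydrolysis.

**Route**

Step 1
Reactants: 1 prop-2-yn-1-ol; 2 bromoethene (vinyl bromide)
Product: 3 pent-4-en-2-yn-1-ol
Conditions: Pd(PPh3)2Cl2 (cat.), CuI (cat.), i-Pr2NH, THF, 0 °C to rt
Reagents that add atoms: none
Why: Sonogashira coupling of the terminal alkyne with the vinyl halide gives the conjugated enynol; no stereocentre is formed.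

Step 2
Reactants: 3 pent-4-en-2-yn-1-ol
Product: 5 (2Z)-3-iodopenta-2,4-dien-1-ol, via cyclic sodium alkenylalanate 4 (not isolated)
Conditions: NaAlH2(OCH2CH2OCH3)2, THF, 0 °C; then I2, −78 °C
Reagents that add atoms: iodine, II
Why: Hydroxyl-directed trans-hydroalumination of the propargylic alcohol places aluminium on C3 inside a five-membered alanate, and iodinolysis with retention gives the (Z)-3-iodo allylic alcohol, which fixes the later allylsilane geometry.

Step 3
Reactants: 5 (2Z)-3-iodopenta-2,4-dien-1-ol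
Product: 6 (2Z)-3-[(trimethylsilyl)methyl]penta-2,4-dien-1-ol
Conditions: Me3SiCH2MgCl (2.5 equiv), Pd(PPh3)4 (cat.), THF, 0 °C to rt
Reagents that add atoms: (trimethylsilyl)methylmagnesium chloride, C[Si](C)(C)C[Mg]Cl
Why: Kumada coupling of the alkenyl iodide proceeds with retention, so CH2SiMe3 ends cis to CH2OH (Z); the first equivalent of Grignard reagent only deprotonates the alcohol.

Step 4
Reactants: 6 (2Z)-3-[(trimethylsilyl)methyl]penta-2,4-dien-1-ol
Product: 7 tert-butyl({(2Z)-3-[(trimethylsilyl)methyl]penta-2,4-dien-1-yl}oxy)diphenylsilane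
Conditions: t-BuPh2SiCl, imidazole, CH2Cl2, rt
Reagents that add atoms: tert-butyl(chloro)diphenylsilane, CC(C)(C)[Si](Cl)(c1ccccc1)c1ccccc1
Why: Standard silylation of the primary allylic alcohol; the bulky, weakly Lewis-basic silyl ether is chosen to survive TiCl4 in step 9 without ionising.

Step 5
Reactants: 8 2-bromo-3-methylcyclopent-2-en-1-one
Product: 9 rac-2-bromo-5-hydroxy-3-methylcyclopent-2-en-1-one
Conditions: KN(SiMe3)2, THF, −78 °C; then 2-(phenylsulfonyl)-3-phenyloxaziridine, −78 °C; aq NH4Cl
Reagents that add atoms: 2-(phenylsulfonyl)-3-phenyloxaziridine, O=S(=O)(N1OC1c1ccccc1)c1ccccc1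
Why: Kinetic deprotonation of the enone gives the cross-conjugated α′ potassium enolate, which the N-sulfonyloxaziridine hydroxylates (enolate oxidation); the product is racemic.

Step 6
Reactants: 9 rac-2-bromo-5-hydroxy-3-methylcyclopent-2-en-1-one
Product: 10 (5S)-2-bromo-5-hydroxy-3-methylcyclopent-2-en-1-one
Conditions: Burkholderia cepacia lipase, vinyl acetate, t-BuOMe, 30 °C, stopped just past half conversion; chromatography
Reagents that add atoms: none
Why: Lipase-catalysed transesterification is a kinetic resolution: the (R)-alcohol is acetylated and the (S)-alcohol is recovered, which sets the one stereocentre from which all others are relayed.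

Step 7
Reactants: 10 (5S)-2-bromo-5-hydroxy-3-methylcyclopent-2-en-1-one
Product: 11 (5S)-2-bromo-5-[(tert-butyldimethylsilyl)oxy]-3-methylcyclopent-2-en-1-one
Conditions: t-BuMe2SiCl, imidazole, DMF, rt
Reagents that add atoms: tert-butyl(chloro)dimethylsilane, CC(C)(C)[Si](C)(C)Cl
Why: Silylation under neutral conditions leaves the α′ stereocentre untouched and installs the bulky group that later shields one enone face and disfavours migration of C2.

Step 8
Reactants: 7 tert-butyl({(2Z)-3-[(trimethylsilyl)methyl]penta-2,4-dien-1-yl}oxy)diphenylsilane; 11 (5S)-2-bromo-5-[(tert-butyldimethylsilyl)oxy]-3-methylcyclopent-2-en-1-one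
Product: 13 (5S)-5-[(tert-butyldimethylsilyl)oxy]-2-{(3Z)-5-[(tert-butyldiphenylsilyl)oxy]-3-[(trimethylsilyl)methyl]pent-3-en-1-yl}-3-methylcyclopent-2-en-1-one, via B-alkyl-9-borabicyclononane 12 (not isolated)
Conditions: 9-BBN-H, THF, 0 °C to rt; then 11, Pd(dppf)Cl2 (cat.), AsPh3, K3PO4 (aq), DMF, rt
Reagents that add atoms: none
Why: 9-BBN adds to the monosubstituted alkene of the diene with boron on the terminal carbon and leaves the trisubstituted allylsilane, and the B-alkyl Suzuki–Miyaura coupling with the α-bromo enone forms C5–C6 under phosphate base mild enough for the α′ stereocentre.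

Step 9
Reactants: 13 (5S)-5-[(tert-butyldimethylsilyl)oxy]-2-{(3Z)-5-[(tert-butyldiphenylsilyl)oxy]-3-[(trimethylsilyl)methyl]pent-3-en-1-yl}-3-methylcyclopent-2-en-1-one
Product: 15 cis-fused hydrindanone (2β-silyloxy, 5β-H, 9β-CH2OSi, 10β-CH3, 8-methylidene; C3 ketone bonded to C5), via trichlorotitanium enolate 14 (not isolated)
Conditions: TiCl4 (1.1 equiv), CH2Cl2, −78 °C; Et3N, then aq NaHCO3, −78 °C to rt
Reagents that add atoms: none
Why: Intramolecular Hosomi–Sakurai conjugate allylation: C9 of the allylsilane attacks the TiCl4-activated enone at C10 in a chair-like six-membered closure that forms ring B, the quaternary C10 and, on loss of Me3Si, the exocyclic C8=C12; the short tether translates the (Z)-geometry into C11 syn to the C10 methyl, the allylsilane should add to the enone face anti to the C2 silyloxy group (1,3-relay, which fixes the absolute configuration), and protonation of the enolate from the methyl face (ring B shields the other) gives the cis ring fusion, which is also the thermodynamic one.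

Step 10
Reactants: 16 acetone
Product: 17 2,2-bis(phenylselanyl)propane
Conditions: PhSeH (2 equiv), ZnCl2 (cat.), CH2Cl2, rt
Reagents that add atoms: benzeneselenol, [SeH]c1ccccc1
Why: ZnCl2-catalysed selenoketalisation of acetone with two equivalents of selenol; no stereocentre.

Step 11
Reactants: 15 cis-fused hydrindanone; 17 2,2-bis(phenylselanyl)propane
Product: 18 tertiary β-hydroxy selenide (15 with OH and a 2-(phenylselanyl)propan-2-yl group on C3; C3 epimers)
Conditions: 17, n-BuLi, THF, −78 °C; then 15, −78 °C; aq NH4Cl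
Reagents that add atoms: none
Why: Selenium–lithium exchange gives the tertiary α-selenoalkyllithium, a strongly nucleophilic and weakly basic carbanion that adds to the hindered, enolisable cyclopentanone (1,2-addition); the new carbinol centre C3 may form as either epimer because it becomes the carbonyl carbon in step 12.

Step 12
Reactants: 18 tertiary β-hydroxy selenide
Product: 19 2β-[(tert-butyldimethylsilyl)oxy]-11-[(tert-butyldiphenylsilyl)oxy]-5β-drim-8(12)-en-3-one
Conditions: AgBF4 (1.5 equiv) on basic Al2O3, CH2Cl2, 0 °C to rt, dark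
Reagents that add atoms: none
Why: Silver ion binds the tertiary selenide and heterolysis of C4–Se gives a tertiary cation (CMe2+) next to the carbinol C3; the C3–C5 bond then shifts to C4 while the hydroxyl oxygen closes to the carbonyl, so the five-membered ring C3–C2–C1–C10–C5 becomes the six-membered ring A with C4 inserted between C3 and C5. The closest known reaction type is the semipinacol (Tiffeneau–Demjanov-type) ring enlargement of β-hydroxy selenides of cycloalkanones to their 2,2-dialkyl homologues. No ring is closed by cyclisation: ring A arises by a 1,2-alkyl shift (5 → 6 enlargement) and ring B is untouched. No new stereocentre is formed: C5 migrates with retention, which carries the cis ring fusion (H5 syn to the C10 methyl) from 18 into 19, the carbinol centre C3 disappears and C4 is not stereogenic. The step needs C5 rather than C2 to migrate, which the tertiary, electron-rich C5 and the σ-withdrawing silyloxy group on C2 secure; it also needs ionisation at C4 only and no free Brønsted acid, which the selenium leaving group and the basic alumina secure, so that the exocyclic C8=C12 alkene and both silyl ethers survive.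

Step 13
Reactants: 19 2β-[(tert-butyldimethylsilyl)oxy]-11-[(tert-butyldiphenylsilyl)oxy]-5β-drim-8(12)-en-3-one
Product: 20 11-[(tert-butyldiphenylsilyl)oxy]-2β-hydroxy-5β-drim-8(12)-en-3-one
Conditions: camphorsulfonic acid (cat.), MeOH/CH2Cl2, 0 °C to rt
Reagents that add atoms: none
Why: Acid-catalysed methanolysis removes the secondary tert-butyldimethylsilyl ether while the primary tert-butyldiphenylsilyl ether, far more stable to acid, stays, and the weak acid leaves the exocyclic alkene in place.

Step 14
Reactants: 20 11-[(tert-butyldiphenylsilyl)oxy]-2β-hydroxy-5β-drim-8(12)-en-3-one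
Product: 21 2α-acetoxy-11-[(tert-butyldiphenylsilyl)oxy]-5β-drim-8(12)-en-3-one
Conditions: AcOH, PPh3, DIAD, toluene, 0 °C to rt
Reagents that add atoms: acetic acid, CC(=O)O
Why: Mitsunobu esterification displaces the activated C2 oxygen by acetate with inversion (SN2 at the α-keto carbon, acetate entering from the α-face away from the C10 and 4β methyl groups), turning the relay centre into the 2α-acetate of the target.

Step 15
Reactants: 21 2α-acetoxy-11-[(tert-butyldiphenylsilyl)oxy]-5β-drim-8(12)-en-3-one
Product: 22 2α-acetoxy-11-hydroxy-5β-drim-8(12)-en-3-one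
Conditions: HF·pyridine, pyridine, THF, 0 °C to rt
Reagents that add atoms: none
Why: Fluoride cleaves the silyl ether; the buffered, non-basic medium leaves the α-acetoxy ketone and the alkene untouched.

Step 16
Reactants: 22 2α-acetoxy-11-hydroxy-5β-drim-8(12)-en-3-one; 23 isofraxidin (7-hydroxy-6,8-dimethoxy-2H-chromen-2-one)
Product: 24 7-{[(2R,5S,9S,10S)-2-acetoxy-3-oxo-5β-drim-8(12)-en-11-yl]oxy}-6,8-dimethoxy-2H-chromen-2-one (target)
Conditions: PPh3, DIAD, THF, 0 °C to rt
Reagents that add atoms: none
Why: Mitsunobu etherification of the primary alcohol with the acidic 7-hydroxycoumarin forms the C11–O–aryl bond under neutral conditions that spare the α-acetoxy ketone; no stereocentre is involved.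

**Compound list**
1 | prop-2-yn-1-ol | C#CCO | starting material
2 | bromoethene (vinyl bromide) | C=CBr | starting material
3 | pent-4-en-2-yn-1-ol | C=CC#CCO | intermediate
4 | cyclic sodium alkenylalanate (five-membered O–Al–C ring, Al bearing two 2-methoxyethoxy groups) | [Na+].C=CC1=CCO[Al-]1(OCCOC)OCCOC | intermediate (not isolated)
5 | (2Z)-3-iodopenta-2,4-dien-1-ol | C=C/C(I)=C/CO | intermediate
6 | (2Z)-3-[(trimethylsilyl)methyl]penta-2,4-dien-1-ol | C=C/C(C[Si](C)(C)C)=C/CO | intermediate
7 | tert-butyl({(2Z)-3-[(trimethylsilyl)methyl]penta-2,4-dien-1-yl}oxy)diphenylsilane | C=C/C(C[Si](C)(C)C)=C/CO[Si](c1ccccc1)(c1ccccc1)C(C)(C)C | intermediate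
8 | 2-bromo-3-methylcyclopent-2-en-1-one | CC1=C(Br)C(=O)CC1 | starting material
9 | rac-2-bromo-5-hydroxy-3-methylcyclopent-2-en-1-one | CC1=C(Br)C(=O)C(O)C1 | intermediate
10 | (5S)-2-bromo-5-hydroxy-3-methylcyclopent-2-en-1-one | CC1=C(Br)C(=O)[C@@H](O)C1 | intermediate
11 | (5S)-2-bromo-5-[(tert-butyldimethylsilyl)oxy]-3-methylcyclopent-2-en-1-one | CC1=C(Br)C(=O)[C@@H](O[Si](C)(C)C(C)(C)C)C1 | intermediate
12 | 9-{(3Z)-5-[(tert-butyldiphenylsilyl)oxy]-3-[(trimethylsilyl)methyl]pent-3-en-1-yl}-9-borabicyclo[3.3.1]nonane | B1(CC/C(C[Si](C)(C)C)=C/CO[Si](c2ccccc2)(c2ccccc2)C(C)(C)C)C2CCCC1CCC2 | intermediate (not isolated)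
13 | (5S)-5-[(tert-butyldimethylsilyl)oxy]-2-{(3Z)-5-[(tert-butyldiphenylsilyl)oxy]-3-[(trimethylsilyl)methyl]pent-3-en-1-yl}-3-methylcyclopent-2-en-1-one | CC1=C(CC/C(C[Si](C)(C)C)=C/CO[Si](c2ccccc2)(c2ccccc2)C(C)(C)C)C(=O)[C@@H](O[Si](C)(C)C(C)(C)C)C1 | intermediate
14 | trichlorotitanium enolate of 15 (O–Ti on C3, C3=C5) | C=C1CCC2=C(O[Ti](Cl)(Cl)Cl)[C@@H](O[Si](C)(C)C(C)(C)C)C[C@]2(C)[C@H]1CO[Si](c1ccccc1)(c1ccccc1)C(C)(C)C | intermediate (not isolated)
15 | cis-fused hydrindanone: 2-[(tert-butyldimethylsilyl)oxy]-4-{[(tert-butyldiphenylsilyl)oxy]methyl}-3a-methyl-5-methylideneoctahydro-1H-inden-1-one; in terpenoid locants 2β-OSi, 5β-H, 9β-CH2OSi, 10β-CH3, C3 ketone bonded to C5 | C=C1CC[C@@H]2C(=O)[C@@H](O[Si](C)(C)C(C)(C)C)C[C@]2(C)[C@H]1CO[Si](c1ccccc1)(c1ccccc1)C(C)(C)C | intermediate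
16 | acetone | CC(C)=O | starting material
17 | 2,2-bis(phenylselanyl)propane | CC(C)([Se]c1ccccc1)[Se]c1ccccc1 | intermediate
18 | tertiary β-hydroxy selenide: 15 with OH and 2-(phenylselanyl)propan-2-yl on C3 (C3 epimers, both productive) | C=C1CC[C@@H]2C(O)(C(C)(C)[Se]c3ccccc3)[C@@H](O[Si](C)(C)C(C)(C)C)C[C@]2(C)[C@H]1CO[Si](c1ccccc1)(c1ccccc1)C(C)(C)C | intermediate
19 | 2β-[(tert-butyldimethylsilyl)oxy]-11-[(tert-butyldiphenylsilyl)oxy]-5β-drim-8(12)-en-3-one | C=C1CC[C@@H]2C(C)(C)C(=O)[C@@H](O[Si](C)(C)C(C)(C)C)C[C@]2(C)[C@H]1CO[Si](c1ccccc1)(c1ccccc1)C(C)(C)C | intermediate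
20 | 11-[(tert-butyldiphenylsilyl)oxy]-2β-hydroxy-5β-drim-8(12)-en-3-one | C=C1CC[C@@H]2C(C)(C)C(=O)[C@@H](O)C[C@]2(C)[C@H]1CO[Si](c1ccccc1)(c1ccccc1)C(C)(C)C | intermediate
21 | 2α-acetoxy-11-[(tert-butyldiphenylsilyl)oxy]-5β-drim-8(12)-en-3-one | C=C1CC[C@@H]2C(C)(C)C(=O)[C@H](OC(C)=O)C[C@]2(C)[C@H]1CO[Si](c1ccccc1)(c1ccccc1)C(C)(C)C | intermediate
22 | 2α-acetoxy-11-hydroxy-5β-drim-8(12)-en-3-one | C=C1CC[C@@H]2C(C)(C)C(=O)[C@H](OC(C)=O)C[C@]2(C)[C@H]1CO | intermediate
23 | isofraxidin (7-hydroxy-6,8-dimethoxy-2H-chromen-2-one) | Oc1c(OC)cc2ccc(=O)oc2c1OC | starting material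
24 | 7-{[(2R,5S,9S,10S)-2-acetoxy-3-oxo-5β-drim-8(12)-en-11-yl]oxy}-6,8-dimethoxy-2H-chromen-2-one | C=C1CC[C@@H]2C(C)(C)C(=O)[C@H](OC(C)=O)C[C@]2(C)[C@H]1COc1c(OC)cc2ccc(=O)oc2c1OC | target

**Step count and risks**
Total steps: 16. Longest linear sequence: 12 (steps 1–4, 8, 9, 11–16).

Risk 1, step 9. The C2 silyloxy group is only 1,3 to C10 and may discriminate the two enone faces poorly, so that the allylsilane adds to both and material is lost as the separable wrong diastereomer; the Lewis acid may also protodesilylate the allylsilane. The fallback gives up the substrate relay and sets out from borane 12 and bromo-enone 8. Suzuki–Miyaura coupling as in step 8 gives the achiral 2-alkyl-3-methylcyclopentenone F1, which TiCl4 cyclises to the racemic cis-hydrindanone without C2 oxygen F2. Addition of the lithium reagent from 17 gives the racemic β-hydroxy selenide F3, and AgBF4 on Al2O3 gives the racemic C2-unsubstituted decalone F4. KN(SiMe3)2 and 2-(phenylsulfonyl)-3-phenyloxaziridine then hydroxylate the only enolisable position from the α-face, anti to the axial C10 and 4β methyl groups, to the racemic 2α-hydroxy ketone F5. Lipase-catalysed acetylation of F5 with vinyl acetate (or separation on a chiral stationary phase, then Ac2O/pyridine) returns to the route at 21.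

Risk 2, step 12. The C4 cation may be trapped by the neighbouring hydroxyl (oxirane) or lose a proton (isopropenyl carbinol) instead of triggering the 1,2-shift, and acid set free may move the exocyclic double bond into the ring. The fallback sets out from 18 and makes the oxirane on purpose: Se-methylation with Me3OBF4 and then aqueous KOH give the 2,2-dimethyl spiro-oxirane F6. A catalytic amount of MeAl(OAr)2 (Ar = 4-bromo-2,6-di-tert-butylphenyl) or BF3·OEt2 in CH2Cl2 at −78 °C then opens it at the dimethyl-substituted carbon and effects the ring-enlarging epoxide-to-ketone (Meinwald-type) rearrangement, coming back to the route at 19.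

Risk 3, step 14. At the hindered α-keto carbinol, elimination to the C1=C2 enone or enolisation with retention may outrun SN2 inversion. The fallback sets out from 20 and replaces inversion by removal and reagent-controlled reintroduction of the oxygen. Ac2O/DMAP gives the 2β-acetate F7, SmI2 in THF/MeOH at −78 °C cleaves the α-acetoxy group to the C2-unsubstituted ketone F8, and KN(SiMe3)2 with 2-(phenylsulfonyl)-3-phenyloxaziridine hydroxylates from the α-face to the 2α-hydroxy ketone F9. Ac2O/pyridine then returns to the route at 21.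

**Further compounds**
F1 | step 9 | 2-{(3Z)-5-[(tert-butyldiphenylsilyl)oxy]-3-[(trimethylsilyl)methyl]pent-3-en-1-yl}-3-methylcyclopent-2-en-1-one | CC1=C(CC/C(C[Si](C)(C)C)=C/CO[Si](c2ccccc2)(c2ccccc2)C(C)(C)C)C(=O)CC1
F2 | step 9 | racemic cis-fused hydrindanone without C2 oxygen (relative configuration 5β-H, 9β-CH2OSi, 10β-CH3) | C=C1CC[C@@H]2C(=O)CC[C@]2(C)[C@H]1CO[Si](c1ccccc1)(c1ccccc1)C(C)(C)C
F3 | step 9 | racemic β-hydroxy selenide from F2 (C3 epimers) | C=C1CC[C@@H]2C(O)(C(C)(C)[Se]c3ccccc3)CC[C@]2(C)[C@H]1CO[Si](c1ccccc1)(c1ccccc1)C(C)(C)C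
F4 | step 9 | racemic 11-[(tert-butyldiphenylsilyl)oxy]-5β-drim-8(12)-en-3-one | C=C1CC[C@@H]2C(C)(C)C(=O)CC[C@]2(C)[C@H]1CO[Si](c1ccccc1)(c1ccccc1)C(C)(C)C
F5 | step 9 | racemic 11-[(tert-butyldiphenylsilyl)oxy]-2α-hydroxy-5β-drim-8(12)-en-3-one | C=C1CC[C@@H]2C(C)(C)C(=O)[C@H](O)C[C@]2(C)[C@H]1CO[Si](c1ccccc1)(c1ccccc1)C(C)(C)C
F6 | step 12 | 2,2-dimethyl spiro-oxirane on C3 of the hydrindane (C3 epimers) | C=C1CC[C@@H]2C3(OC3(C)C)[C@@H](O[Si](C)(C)C(C)(C)C)C[C@]2(C)[C@H]1CO[Si](c1ccccc1)(c1ccccc1)C(C)(C)C
F7 | step 14 | 2β-acetoxy-11-[(tert-butyldiphenylsilyl)oxy]-5β-drim-8(12)-en-3-one | C=C1CC[C@@H]2C(C)(C)C(=O)[C@@H](OC(C)=O)C[C@]2(C)[C@H]1CO[Si](c1ccccc1)(c1ccccc1)C(C)(C)C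
F8 | step 14 | 11-[(tert-butyldiphenylsilyl)oxy]-5β-drim-8(12)-en-3-one, single enantiomer | C=C1CC[C@@H]2C(C)(C)C(=O)CC[C@]2(C)[C@H]1CO[Si](c1ccccc1)(c1ccccc1)C(C)(C)C
F9 | step 14 | 11-[(tert-butyldiphenylsilyl)oxy]-2α-hydroxy-5β-drim-8(12)-en-3-one, single enantiomer | C=C1CC[C@@H]2C(C)(C)C(=O)[C@H](O)C[C@]2(C)[C@H]1CO[Si](c1ccccc1)(c1ccccc1)C(C)(C)C
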